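**Plan**
Numbering (daucane): ring A = C1 (quaternary, methyl C15), C2, C3, C4 (carbinol, isopropyl), C5; ring B = C1, C5, C6 (ester carbinol), C7, C8 (methyl), C9, C10.
Feature used: ring A carries the contiguous centres C1, C5 and C4; C4–C5 is the aldol bond of a β-hydroxy ketone with its carbonyl at C6, and C1 is β to that carbonyl.
Cuts, in order: ester O–CO; C6 carbinol back to ketone; C8=C9 of ring B (metathesis); C4–C5 and C1–C15 together (aldol and methyl conjugate addition); C6–C7 (methallylation); C1–C2 (carbocupration of an ynoate).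
Forward: an allyl ynoate and a ketal-protected 4-methyl-3-oxopentyl cuprate give a (Z)-enoate, which is taken to the acyclic (Z)-keto-enone; ring A closes first, ring B second, then reduction and esterification.
Stereochemistry: enone geometry from syn carbocupration; C1 from the chiral copper catalyst reading that geometry; C5 and C4 from the aluminium-bridged aldol closure; C6 from hydride delivery by the C4 hydroxyl.

Key step: step 9

Remark: the sense of induction of the phosphoramidite on this acyclic enone is settled by one calibration run; whichever hand of the ligand proves to furnish 20, nothing else changes.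

**Step 1**
Reactants: 1 pent-1-en-4-yne; 2 methyl chloroformate
Product: 4 methyl hex-5-en-2-ynoate, via lithium acetylide 3 (not isolated)
Conditions: n-BuLi (1.0 equiv), THF, −78 °C; then 2, −78 to 0 °C; aq. NH4Cl
Reagents that add atoms: methyl chloroformate 2, COC(=O)Cl
Why: Kinetic deprotonation of the terminal alkyne C–H and C-acylation of the acetylide by the chloroformate (acetylide alkoxycarbonylation) should give the ynoate, the cold, base-free quench keeping the skipped enyne from isomerising.

**Step 2**
Reactants: 5 4-methylpent-1-en-3-one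
Product: 7 2-(2-bromoethyl)-2-(propan-2-yl)-1,3-dioxolane, via bromo ketone 6 (not isolated)
Conditions: HBr (gas), CH2Cl2, 0 °C; then HOCH2CH2OH, TsOH·H2O (cat.), rt
Reagents that add atoms: hydrogen bromide, Br; ethane-1,2-diol, OCCO
Why: Conjugate hydrobromination of the vinyl ketone followed by acid-catalysed ketalisation of the β-bromo ketone is the standard one-flask route to β-halo ketals.

**Step 3**
Reactants: 7 2-(2-bromoethyl)-2-(propan-2-yl)-1,3-dioxolane; 4 methyl hex-5-en-2-ynoate
Product: 10 methyl (2Z)-3-{2-[2-(propan-2-yl)-1,3-dioxolan-2-yl]ethyl}hexa-2,5-dienoate, via Grignard reagent 8 (not isolated), via magnesium cuprate 9 (not isolated)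
Conditions: 7 (2.4 equiv), Mg, THF, 25 °C; CuBr·SMe2 (1.2 equiv), −45 °C; 4 (1 equiv), −78 °C; MeOH then aq. NH4Cl at −78 °C
Reagents that add atoms: none
Why: Syn carbocupration of the alkynoate at −78 °C puts alkyl and copper on the same side of the triple bond and the vinylcopper is protonated with retention, so the new chain ends trans and the allyl group cis to the ester, which fixes the (Z) geometry; an ester is used because the vinylcopper of an ynoate holds its configuration at this temperature.

**Step 4**
Reactants: 10 methyl (2Z)-3-{2-[2-(propan-2-yl)-1,3-dioxolan-2-yl]ethyl}hexa-2,5-dienoate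
Product: 11 (2Z)-3-{2-[2-(propan-2-yl)-1,3-dioxolan-2-yl]ethyl}hexa-2,5-dien-1-ol
Conditions: i-Bu2AlH (2.5 equiv), CH2Cl2, −78 °C; aq. potassium sodium tartrate
Reagents that add atoms: none
Why: 1,2-Reduction of the conjugated ester by i-Bu2AlH should give the allylic alcohol without touching the ketal or the double-bond geometry.

**Step 5**
Reactants: 11 (2Z)-3-{2-[2-(propan-2-yl)-1,3-dioxolan-2-yl]ethyl}hexa-2,5-dien-1-ol
Product: 12 (6Z)-8-hydroxy-2-methyl-6-(prop-2-en-1-yl)oct-6-en-3-one
Conditions: PPTS (0.2 equiv), acetone/H2O 10:1, 40 °C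
Reagents that add atoms: water, O
Why: Mild acid-catalysed ketal hydrolysis frees the isopropyl ketone at the stage where the only other sensitive group is a primary allylic alcohol, which tolerates PPTS, so that no acid is needed later on the β,γ-unsaturated ketone.

**Step 6**
Reactants: 12 (6Z)-8-hydroxy-2-methyl-6-(prop-2-en-1-yl)oct-6-en-3-one
Product: 13 (2Z)-7-methyl-6-oxo-3-(prop-2-en-1-yl)oct-2-enal
Conditions: MnO2 (activated, excess), CH2Cl2, rt
Reagents that add atoms: none
Why: MnO2 oxidises only the allylic alcohol, under neutral conditions that should keep the (Z) geometry and leave the saturated ketone alone.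

**Step 7**
Reactants: 13 (2Z)-7-methyl-6-oxo-3-(prop-2-en-1-yl)oct-2-enal; 14 4,4,5,5-tetramethyl-2-(2-methylprop-2-en-1-yl)-1,3,2-dioxaborolane
Product: 15 (6Z)-8-hydroxy-2,10-dimethyl-6-(prop-2-en-1-yl)undeca-6,10-dien-3-one (racemic at C8)
Conditions: 14 (1.3 equiv), CH2Cl2 (1 M), rt; then aq. NaHCO3
Reagents that add atoms: 4,4,5,5-tetramethyl-2-(2-methylprop-2-en-1-yl)-1,3,2-dioxaborolane 14, C=C(C)CB1OC(C)(C)C(C)(C)O1
Why: Uncatalysed allylboration through a six-membered chair transition state adds the methallyl group to the aldehyde and not to the hindered ketone and brings in no base that could move the skipped double bonds; the carbinol centre is lost in the next step.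

**Step 8**
Reactants: 15 (6Z)-8-hydroxy-2,10-dimethyl-6-(prop-2-en-1-yl)undeca-6,10-dien-3-one
Product: 16 (6Z)-2,10-dimethyl-6-(prop-2-en-1-yl)undeca-6,10-diene-3,8-dione
Conditions: Dess–Martin periodinane (1.3 equiv), NaHCO3, CH2Cl2, 0 °C; used at once
Reagents that add atoms: none
Why: Dess–Martin oxidation under buffered, non-basic conditions is the usual way to a β,γ-unsaturated ketone from a homoallylic alcohol without moving the double bond into conjugation.

**Step 9**
Reactants: 16 (6Z)-2,10-dimethyl-6-(prop-2-en-1-yl)undeca-6,10-diene-3,8-dione; 17 trimethylaluminium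
Product: 20 1-[(1R,2R,5R)-2-hydroxy-5-methyl-2-(propan-2-yl)-5-(prop-2-en-1-yl)cyclopentyl]-3-methylbut-3-en-1-one, via aluminium enolate 18 (not isolated), via aluminium aldolate 19 (not isolated)
Conditions: AlMe3 (2 equiv), Cu(O2CC4H3S) (CuTC, 10 mol%), non-meso N,N-bis(1-phenylethyl)dibenzo[d,f][1,3,2]dioxaphosphepin-6-amine (20 mol%, the antipode that gives the (R)-enolate 18), Et2O, −30 to 0 °C; aq. potassium sodium tartrate, −20 °C
Reagents that add atoms: trimethylaluminium 17, C[Al](C)C
Why: AlMe3 transfers methyl to the copper–phosphoramidite complex, which adds it to C1 of the s-cis enone through a π-complex and a trivalent copper intermediate and releases the (Z)-dimethylaluminium enolate 18, formed at C5 only (C1–C15 made). The closest known reactions are the copper-catalysed asymmetric conjugate addition of AlMe3 to β,β-disubstituted enones that creates quaternary carbons and the tandem conjugate addition–aldol cyclisation of enone-ketones, combined here on an acyclic keto-enone. Ring A closes by a 5-(enolexo)-exo-trig aldol addition of C5 to the isopropyl ketone carbon C4, the only ring size this enolate can reach. C1 is controlled by the ligand reading the (Z)-enone set in step 3; C4 by the aluminium bridge between enolate oxygen and ketone oxygen, which leaves the hydroxyl cis to the acyl group; C5 by allylic 1,3-strain in the enolate, which turns the methyl group of C1 and not the allyl group toward the O–Al side, so that C4 adds to the face that leaves the acyl group cis to methyl and trans to allyl. Since the aldolate 19 can re-open, the ring can also settle thermodynamically into this same isomer, whose acyl group is trans to both allyl and isopropyl. The step needs 1,4- and not 1,2-addition of methyl and an untouched methallyl ketone, which the soft copper catalyst, the weakly basic aluminium reagent at −30 °C and a cold buffered quench should secure.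

**Step 10**
Reactants: 20 1-[(1R,2R,5R)-2-hydroxy-5-methyl-2-(propan-2-yl)-5-(prop-2-en-1-yl)cyclopentyl]-3-methylbut-3-en-1-one
Product: 21 (3R,3aR,8aR)-3-hydroxy-6,8a-dimethyl-3-(propan-2-yl)-2,3,3a,5,8,8a-hexahydroazulen-4(1H)-one
Conditions: second-generation Grubbs catalyst (5 mol%), 1,4-benzoquinone (10 mol%), CH2Cl2 (5 mM), 40 °C
Reagents that add atoms: none
Why: Ring-closing metathesis of the allyl alkene with the 1,1-disubstituted methallyl alkene should close ring B as the trisubstituted cycloheptene with loss of ethene, the two chains being trans on ring A (trans-fused hydroazulene) and benzoquinone holding back ruthenium hydride isomerisation.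

**Step 11**
Reactants: 21 (3R,3aR,8aR)-3-hydroxy-6,8a-dimethyl-3-(propan-2-yl)-2,3,3a,5,8,8a-hexahydroazulen-4(1H)-one
Product: 22 (3R,3aS,4S,8aR)-6,8a-dimethyl-3-(propan-2-yl)-1,2,3,3a,4,5,8,8a-octahydroazulene-3,4-diol
Conditions: Me4NBH(OAc)3 (5 equiv), MeCN/AcOH 1:1, −30 to −10 °C
Reagents that add atoms: none
Why: In this hydroxyl-directed (Evans–Saksena type) reduction the C4 hydroxyl exchanges an acetate on boron and the hydride is delivered within a chair-like six-membered transition state to the face of C6 on the side of O4, which in the trans-fused ring is the face syn to the angular methyl, so that the new C6–H ends anti to C5–H and the two hydroxyls anti.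

**Step 12**
Reactants: 22 (3R,3aS,4S,8aR)-6,8a-dimethyl-3-(propan-2-yl)-1,2,3,3a,4,5,8,8a-octahydroazulene-3,4-diol; 23 3,4-dimethoxybenzoyl chloride (veratroyl chloride)
Product: 24 (3R,3aS,4S,8aR)-3-hydroxy-6,8a-dimethyl-3-(propan-2-yl)-1,2,3,3a,4,5,8,8a-octahydroazulen-4-yl 3,4-dimethoxybenzoate
Conditions: 23 (1.5 equiv), pyridine, DMAP (cat.), CH2Cl2, 0 °C to rt
Reagents that add atoms: 3,4-dimethoxybenzoyl chloride 23, COc1ccc(C(=O)Cl)cc1OC
Why: DMAP-catalysed acylation by the acid chloride should take place only at the secondary C6 hydroxyl, the tertiary C4 hydroxyl being too hindered.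

**Compound list**
1 | pent-1-en-4-yne | C=CCC#C | starting material
2 | methyl chloroformate | COC(=O)Cl | starting material
3 | lithium pent-4-en-1-yn-1-ide (not isolated) | [Li]C#CCC=C | intermediate
4 | methyl hex-5-en-2-ynoate | COC(=O)C#CCC=C | intermediate
5 | 4-methylpent-1-en-3-one | C=CC(=O)C(C)C | starting material
6 | 1-bromo-4-methylpentan-3-one (not isolated) | BrCCC(=O)C(C)C | intermediate
7 | 2-(2-bromoethyl)-2-(propan-2-yl)-1,3-dioxolane | BrCCC1(C(C)C)OCCO1 | intermediate
8 | {2-[2-(propan-2-yl)-1,3-dioxolan-2-yl]ethyl}magnesium bromide (not isolated) | Br[Mg]CCC1(C(C)C)OCCO1 | intermediate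
9 | bromomagnesium bis{2-[2-(propan-2-yl)-1,3-dioxolan-2-yl]ethyl}cuprate (not isolated) | CC(C)C1(CC[Cu-]CCC2(C(C)C)OCCO2)OCCO1.[Mg+]Br | intermediate
10 | methyl (2Z)-3-{2-[2-(propan-2-yl)-1,3-dioxolan-2-yl]ethyl}hexa-2,5-dienoate | COC(=O)/C=C(\CC=C)CCC1(C(C)C)OCCO1 | intermediate
11 | (2Z)-3-{2-[2-(propan-2-yl)-1,3-dioxolan-2-yl]ethyl}hexa-2,5-dien-1-ol | OC/C=C(\CC=C)CCC1(C(C)C)OCCO1 | intermediate
12 | (6Z)-8-hydroxy-2-methyl-6-(prop-2-en-1-yl)oct-6-en-3-one | OC/C=C(\CC=C)CCC(=O)C(C)C | intermediate
13 | (2Z)-7-methyl-6-oxo-3-(prop-2-en-1-yl)oct-2-enal | O=C/C=C(\CC=C)CCC(=O)C(C)C | intermediate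
14 | 4,4,5,5-tetramethyl-2-(2-methylprop-2-en-1-yl)-1,3,2-dioxaborolane | C=C(C)CB1OC(C)(C)C(C)(C)O1 | starting material
15 | (6Z)-8-hydroxy-2,10-dimethyl-6-(prop-2-en-1-yl)undeca-6,10-dien-3-one, racemic at C8 | C=C(C)CC(O)/C=C(\CC=C)CCC(=O)C(C)C | intermediate
16 | (6Z)-2,10-dimethyl-6-(prop-2-en-1-yl)undeca-6,10-diene-3,8-dione | C=C(C)CC(=O)/C=C(\CC=C)CCC(=O)C(C)C | intermediate
17 | trimethylaluminium | C[Al](C)C | starting material
18 | dimethylaluminium (6R,7Z)-2,6,10-trimethyl-3-oxo-6-(prop-2-en-1-yl)undeca-7,10-dien-8-olate (not isolated) | C=C(C)C/C(O[Al](C)C)=C/[C@@](C)(CC=C)CCC(=O)C(C)C | intermediate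
19 | dimethylaluminium (1R,2R,3R)-3-methyl-2-(3-methylbut-3-enoyl)-1-(propan-2-yl)-3-(prop-2-en-1-yl)cyclopentan-1-olate (not isolated) | C=C(C)CC(=O)[C@@H]1[C@@](C)(CC=C)CC[C@@]1(O[Al](C)C)C(C)C | intermediate
20 | 1-[(1R,2R,5R)-2-hydroxy-5-methyl-2-(propan-2-yl)-5-(prop-2-en-1-yl)cyclopentyl]-3-methylbut-3-en-1-one | C=C(C)CC(=O)[C@@H]1[C@@](C)(CC=C)CC[C@@]1(O)C(C)C | intermediate
21 | (3R,3aR,8aR)-3-hydroxy-6,8a-dimethyl-3-(propan-2-yl)-2,3,3a,5,8,8a-hexahydroazulen-4(1H)-one | O=C1CC(C)=CC[C@@]2(C)CC[C@@](O)(C(C)C)[C@H]12 | intermediate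
22 | (3R,3aS,4S,8aR)-6,8a-dimethyl-3-(propan-2-yl)-1,2,3,3a,4,5,8,8a-octahydroazulene-3,4-diol | O[C@H]1CC(C)=CC[C@@]2(C)CC[C@@](O)(C(C)C)[C@H]12 | intermediate
23 | 3,4-dimethoxybenzoyl chloride | COc1ccc(C(=O)Cl)cc1OC | starting material
24 | (3R,3aS,4S,8aR)-3-hydroxy-6,8a-dimethyl-3-(propan-2-yl)-1,2,3,3a,4,5,8,8a-octahydroazulen-4-yl 3,4-dimethoxybenzoate | COc1ccc(C(=O)O[C@H]2CC(C)=CC[C@@]3(C)CC[C@@](O)(C(C)C)[C@H]23)cc1OC | target

**Count**
Total steps: 12. Longest linear sequence: 11 (steps 1, 3–12; the same length from 5 through steps 2, 3–12).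

**Steps most likely to fail**

Step 9. Methyl delivery may show low facial selectivity because both β-substituents are primary alkyl groups. The aluminium enolate may also close slowly or with poor control of C5 relative to C1, since methyl and allyl differ little in size. The fallback separates the two events. It sets out from 16: the conjugate addition is run alone (the same catalyst, or the sulfonate-bearing N-heterocyclic carbene–copper catalyst known for acyclic trisubstituted enones) and the aluminium enolate is trapped with Me3SiOTf as (6R,7Z)-2,6,10-trimethyl-6-(prop-2-en-1-yl)-8-[(trimethylsilyl)oxy]undeca-7,10-dien-3-one F1. An intramolecular Mukaiyama aldol addition of F1 with TiCl4 in CH2Cl2 at −78 °C, through a titanium chelate between the two oxygens, then comes back to the route at 20.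

Step 11. Exchange of the hindered tertiary hydroxyl on boron may be slow, so that undirected hydride addition from the open face, anti to the angular methyl, takes over and gives the other C6 configuration. The fallback uses that open-face attack on purpose. It sets out from 21: NaBH4 with CeCl3·7H2O in MeOH at −40 °C should give (3R,3aS,4R,8aR)-6,8a-dimethyl-3-(propan-2-yl)-1,2,3,3a,4,5,8,8a-octahydroazulene-3,4-diol F2. Mitsunobu esterification of F2 with 3,4-dimethoxybenzoic acid (PPh3, diisopropyl azodicarboxylate, toluene) inverts the secondary carbinol and installs the ester in one operation, coming back to the route at 24.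

Step 10. Ruthenium hydride may move the methallyl double bond into conjugation with the C6 ketone before ring closure, or the trans-fused seven-membered ring may close slowly and give oligomers. The fallback takes the ketone out of play for the metathesis. It sets out from 20: NaBH4 in MeOH gives (1R,2S,3R)-2-(1-hydroxy-3-methylbut-3-en-1-yl)-3-methyl-1-(propan-2-yl)-3-(prop-2-en-1-yl)cyclopentan-1-ol F3, as both carbinol epimers, which does not matter. Ring-closing metathesis of F3 (second-generation Hoveyda–Grubbs catalyst, toluene, 80 °C) gives (3R,3aS,8aR)-6,8a-dimethyl-3-(propan-2-yl)-1,2,3,3a,4,5,8,8a-octahydroazulene-3,4-diol F4 as both C4 epimers. Dess–Martin oxidation of the secondary hydroxyl of F4 comes back to the route at 21.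

**Further compounds**
F1 | step 9 | (6R,7Z)-2,6,10-trimethyl-6-(prop-2-en-1-yl)-8-[(trimethylsilyl)oxy]undeca-7,10-dien-3-one | C=C(C)C/C(O[Si](C)(C)C)=C/[C@@](C)(CC=C)CCC(=O)C(C)C
F2 | step 11 | (3R,3aS,4R,8aR)-6,8a-dimethyl-3-(propan-2-yl)-1,2,3,3a,4,5,8,8a-octahydroazulene-3,4-diol | O[C@@H]1CC(C)=CC[C@@]2(C)CC[C@@](O)(C(C)C)[C@H]12
F3 | step 10 | (1R,2S,3R)-2-(1-hydroxy-3-methylbut-3-en-1-yl)-3-methyl-1-(propan-2-yl)-3-(prop-2-en-1-yl)cyclopentan-1-ol, both carbinol epimers | C=C(C)CC(O)[C@@H]1[C@@](C)(CC=C)CC[C@@]1(O)C(C)C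
F4 | step 10 | (3R,3aS,8aR)-6,8a-dimethyl-3-(propan-2-yl)-1,2,3,3a,4,5,8,8a-octahydroazulene-3,4-diol, both C4 epimers | OC1CC(C)=CC[C@@]2(C)CC[C@@](O)(C(C)C)[C@H]12
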